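**Plan**

- Target numbering: C1 is the quaternary carbinol carrying C7H2OBz, C2 the ketone, C3=C4 the alkene, C5 the free carbinol, C6 the benzoate carbon.
- Retrosynthetic cuts, in order: the PMB ether on O5; the C3=C4 double bond (back to a C4 β-ketol); the C3–C4 σ bond; the C7–O benzoate bond and the C1–C7 bond (an oxirane built on a ketone); a sugar exocyclic alkene (from a 6-iodide); the O-2/O-3 pattern (from a 2,3-anhydro sugar).
- Enabling feature: the carbocycle has its C2 ketone between the fully substituted C1 and the C3 methine and is oxygenated at C1, C6 and C5. This is a 2-deoxyinosose, so C3–C4 is the aldol bond of the 5-keto aldehyde released by a 6-deoxyhex-5-enopyranoside (sugar C-4, C-5, C-6, C-1, C-2, C-3 become C1 to C6), and only C3 can act as the enol carbon.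
- Forward: every substituent is placed on the pyranose ring of a commercial glucoside in one linear sequence; the carbocycle is the only ring formed (step 13), followed by dehydration and PMB removal.
- Stereochemistry: absolute configuration from D-glucose; C5 and C6 (sugar C-2, C-3, D-altro) from epoxide closure and trans-diaxial opening; C1 (sugar C-4) from delivery of the ylide carbon to the α face of the 4-ulose; the C4 carbinol made in the key step is eliminated.

Key step: step 13

Remarks on the chemistry:
- Compound 1 is taken as a catalogue chemical (the benzaldehyde acetal of methyl α-D-glucopyranoside).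
- Pyranosides carry sugar locants (C-1 to C-6). Compounds 12 and 14–16 are named as 4-C-substituted D-idosides: tertiary O-4 on the β face (cis to O-2, trans to O-3), branch carbon on the α face.
- Carbocycles carry the target numbering given above.
- Compound 19 is drawn as the C4 epimer usually favoured in this rearrangement (hydroxyl trans to the 1,3-related benzoate); the other epimer would serve equally in step 14.
- Numbered as starting materials are 1 and the three reagents whose atoms persist into the target (6, 11, 13); reagents whose atoms are later removed appear only on the reagent lines.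

**Route**

Step 1
Reactants: 1 methyl 4,6-O-benzylidene-α-D-glucopyranoside
Product: 2 methyl 4,6-O-benzylidene-2,3-di-O-tosyl-α-D-glucopyranoside
Conditions: TsCl (3 equiv), pyridine, DMAP (cat.), rt→40 °C
Reagents that add atoms: p-toluenesulfonyl chloride, Cc1ccc(S(=O)(=O)Cl)cc1
Why: Standard sulfonylation of the two equatorial secondary hydroxyls of the conformationally locked diol; no stereocentre is touched.

Step 2
Reactants: 2 methyl 4,6-O-benzylidene-2,3-di-O-tosyl-α-D-glucopyranoside
Product: 4 methyl 2,3-anhydro-4,6-O-benzylidene-α-D-allopyranoside, via monotosylate alkoxide 3 (not isolated)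
Conditions: NaOMe, MeOH–CH2Cl2, 0 °C→rt
Reagents that add atoms: none
Why: Methoxide cleaves the 2-O-sulfonate at sulfur (its alkoxide, next to the anomeric centre, is the better leaving group) and the freed O-2 alkoxide displaces the C-3 tosylate with inversion in a Williamson-type closure, placing the oxirane on the α face (allo).

Step 3
Reactants: 4 methyl 2,3-anhydro-4,6-O-benzylidene-α-D-allopyranoside
Product: 5 methyl 4,6-O-benzylidene-2-O-(4-methoxybenzyl)-α-D-altropyranoside
Conditions: 4-MeOC6H4CH2OH (neat, excess), NaH (0.3 equiv), 100 °C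
Reagents that add atoms: 4-methoxybenzyl alcohol, COc1ccc(CO)cc1
Why: Alkoxide opening of the rigid trans-fused anhydro sugar is trans-diaxial, so the nucleophile enters C-2 from the β face and leaves the axial 3-OH on the α face, giving the D-altro configuration with O-2 and O-3 already differentiated.

Step 4
Reactants: 5 methyl 4,6-O-benzylidene-2-O-(4-methoxybenzyl)-α-D-altropyranoside; 6 benzoyl chloride
Product: 7 methyl 3-O-benzoyl-4,6-O-benzylidene-2-O-(4-methoxybenzyl)-α-D-altropyranoside
Conditions: BzCl, pyridine, DMAP (cat.), CH2Cl2, 0 °C→rt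
Reagents that add atoms: benzoyl chloride (6), O=C(Cl)c1ccccc1
Why: DMAP-catalysed acylation of the single free (axial) hydroxyl installs the ester that becomes the C6 benzoate of the target.

Step 5
Reactants: 7 methyl 3-O-benzoyl-4,6-O-benzylidene-2-O-(4-methoxybenzyl)-α-D-altropyranoside
Product: 8 methyl 3-O-benzoyl-2-O-(4-methoxybenzyl)-α-D-altropyranoside
Conditions: AcOH–H2O (4:1), 60 °C
Reagents that add atoms: none
Why: Mild acetal hydrolysis removes the benzylidene group while the PMB ether, the benzoate and the methyl glycoside should survive aqueous acetic acid.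

Step 6
Reactants: 8 methyl 3-O-benzoyl-2-O-(4-methoxybenzyl)-α-D-altropyranoside
Product: 9 methyl 3-O-benzoyl-6-O-(tert-butyldimethylsilyl)-2-O-(4-methoxybenzyl)-α-D-altropyranoside
Conditions: TBSCl (1.1 equiv), imidazole, CH2Cl2, 0 °C
Reagents that add atoms: tert-butyldimethylsilyl chloride, CC(C)(C)[Si](C)(C)Cl
Why: Silylation is selective for the primary 6-OH over the secondary 4-OH on steric grounds, and the weak base should not move the 3-benzoate.

Step 7
Reactants: 9 methyl 3-O-benzoyl-6-O-(tert-butyldimethylsilyl)-2-O-(4-methoxybenzyl)-α-D-altropyranoside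
Product: 10 methyl 3-O-benzoyl-6-O-(tert-butyldimethylsilyl)-2-O-(4-methoxybenzyl)-α-D-arabino-hexopyranosid-4-ulose
Conditions: Dess–Martin periodinane, CH2Cl2, rt
Reagents that add atoms: none
Why: Dess–Martin oxidation of the only free alcohol is near-neutral, which should spare the α-benzoyloxy ketone from enolisation and β-elimination; the ketone should be carried on without long storage.

Step 8
Reactants: 10 methyl 3-O-benzoyl-6-O-(tert-butyldimethylsilyl)-2-O-(4-methoxybenzyl)-α-D-arabino-hexopyranosid-4-ulose; 11 trimethylsulfoxonium iodide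
Product: 12 methyl 4,4¹-anhydro-3-O-benzoyl-6-O-(tert-butyldimethylsilyl)-4-C-(hydroxymethyl)-2-O-(4-methoxybenzyl)-α-D-idopyranoside (spiro-oxirane: O on the β face; CH2 on the α face)
Conditions: Me3S(O)I, NaH, DMSO–THF, 0 °C→rt (ylide preformed)
Reagents that add atoms: trimethylsulfoxonium iodide (11), C[S+](C)(C)=O.[I-]
Why: Corey–Chaykovsky epoxidation with the sulfoxonium ylide adds reversibly, so the new C–C bond should settle equatorial on the α face, away from the syn-axial 2-O-PMB group, and closure puts the oxirane oxygen on the β face, which sets the quaternary centre (target C1) with its oxygen trans to the 3-benzoate.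

Step 9
Reactants: 12 the spiro-oxirane; 13 benzoic acid
Product: 14 methyl 3-O-benzoyl-4-C-(benzoyloxymethyl)-6-O-(tert-butyldimethylsilyl)-2-O-(4-methoxybenzyl)-α-D-idopyranoside
Conditions: PhCO2H (3 equiv), Cs2CO3 (0.2 equiv), DMF, 70 °C
Reagents that add atoms: benzoic acid (13), O=C(O)c1ccccc1
Why: Carboxylate SN2 opening of the 2,2-disubstituted oxirane at its CH2 carbon leaves the quaternary carbon untouched (configuration retained) and gives the primary benzoate and the free tertiary alcohol directly; the excess acid keeps the tertiary alkoxide protonated and should suppress acyl migration.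

Step 10
Reactants: 14 methyl 3-O-benzoyl-4-C-(benzoyloxymethyl)-6-O-(tert-butyldimethylsilyl)-2-O-(4-methoxybenzyl)-α-D-idopyranoside
Product: 15 methyl 3-O-benzoyl-4-C-(benzoyloxymethyl)-2-O-(4-methoxybenzyl)-α-D-idopyranoside
Conditions: HF·pyridine, THF–pyridine, 0 °C→rt
Reagents that add atoms: none
Why: Fluoride cleavage of the primary silyl ether under non-basic conditions should leave the esters, the PMB ether and the glycoside untouched and avoid benzoyl migration.

Step 11
Reactants: 15 methyl 3-O-benzoyl-4-C-(benzoyloxymethyl)-2-O-(4-methoxybenzyl)-α-D-idopyranoside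
Product: 16 methyl 3-O-benzoyl-4-C-(benzoyloxymethyl)-6-deoxy-6-iodo-2-O-(4-methoxybenzyl)-α-D-idopyranoside
Conditions: I2, PPh3, imidazole, toluene, 60 °C
Reagents that add atoms: iodine, II
Why: Appel-type iodination (PPh3/I2/imidazole) substitutes the primary hydroxyl by SN2 at C-6, while the hindered tertiary hydroxyl is not expected to react.

Step 12
Reactants: 16 methyl 3-O-benzoyl-4-C-(benzoyloxymethyl)-6-deoxy-6-iodo-2-O-(4-methoxybenzyl)-α-D-idopyranoside
Product: 17 methyl 3-O-benzoyl-4-C-(benzoyloxymethyl)-6-deoxy-2-O-(4-methoxybenzyl)-hex-5-enopyranoside (C-1 to C-4 as in 16; exocyclic C-5=C-6)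
Conditions: AgF, pyridine, rt, dark
Reagents that add atoms: none
Why: Silver-assisted E2 dehydroiodination of 6-deoxy-6-iodo glycosides is the standard entry to exocyclic enol ethers and uses no base strong enough to shift or cleave the benzoates.

Step 13
Reactants: 17 the hex-5-enopyranoside
Product: 19 [(1R,4R,5R,6S)-6-(benzoyloxy)-1,4-dihydroxy-5-[(4-methoxybenzyl)oxy]-2-oxocyclohexyl]methyl benzoate, via mercurated keto-aldehyde 18 (not isolated)
Conditions: Hg(OCOCF3)2 (10 mol%), acetone–H2O (4:1), rt
Reagents that add atoms: water, O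
Why: Ferrier carbocyclisation: Hg(II) adds to the electron-rich exocyclic enol ether with water at C-5, the hemiketal opens and methanol is lost from the anomeric hemiacetal to give the acyclic 5-keto aldehyde 18 with a C–Hg bond at C-6, which adds to the aldehyde as a mercury enolate equivalent and releases Hg(II) on protonolysis. This is the known rearrangement of 6-deoxyhex-5-enopyranosides to 2-deoxyinosose-type cyclohexanones, here applied to a 4-C-branched substrate. The six-membered ring closes in the 6-(enolexo)-exo-trig mode and forms the C3–C4 bond. The one new stereocentre, the C4 carbinol, is set by the chair-like aldol transition state and is expected mainly trans to the C6 benzoate, but it is erased in step 14. The step needs one enol regiochemistry and chemoselective mercuration: the mercurated CH2 is the only nucleophilic α-carbon because the other α-position is the fully substituted C1, which also rules out β-elimination of the C6 benzoate, and the enol ether is far more reactive toward Hg(II) than the anisyl ring. The three existing stereocentres are not involved.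

Step 14
Reactants: 19 the β-hydroxy ketone
Product: 21 [(1R,5R,6S)-6-(benzoyloxy)-1-hydroxy-5-[(4-methoxybenzyl)oxy]-2-oxocyclohex-3-en-1-yl]methyl benzoate, via β-mesyloxy ketone 20 (not isolated)
Conditions: MsCl (1.2 equiv), Et3N, CH2Cl2, 0 °C
Reagents that add atoms: none
Why: The secondary β-hydroxyl is mesylated and the β-mesyloxy ketone undergoes E1cB elimination through the C3 enolate in the same flask to give the conjugated enone; with a small excess of MsCl at 0 °C the hindered tertiary α-hydroxyl is not expected to be sulfonylated.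

Step 15
Reactants: 21 the PMB-protected enone
Product: 22 [(1R,5R,6S)-6-(benzoyloxy)-1,5-dihydroxy-2-oxocyclohex-3-en-1-yl]methyl benzoate (target)
Conditions: DDQ, CH2Cl2–pH 7 buffer (10:1), 0 °C→rt
Reagents that add atoms: none
Why: Oxidative PMB cleavage with DDQ in wet dichloromethane is neutral and should leave the benzoates, the electron-poor enone and the free carbinols intact.

**Compound list**

1 | methyl 4,6-O-benzylidene-α-D-glucopyranoside | CO[C@H]1O[C@@H]2CO[C@@H](c3ccccc3)O[C@H]2[C@H](O)[C@H]1O | starting material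
2 | methyl 4,6-O-benzylidene-2,3-di-O-tosyl-α-D-glucopyranoside | CO[C@H]1O[C@@H]2CO[C@@H](c3ccccc3)O[C@H]2[C@H](OS(=O)(=O)c4ccc(C)cc4)[C@H]1OS(=O)(=O)c5ccc(C)cc5 | intermediate
3 | sodium 2-alkoxide of methyl 4,6-O-benzylidene-3-O-tosyl-α-D-glucopyranoside (not isolated) | CO[C@H]1O[C@@H]2CO[C@@H](c3ccccc3)O[C@H]2[C@H](OS(=O)(=O)c4ccc(C)cc4)[C@H]1[O-].[Na+] | intermediate
4 | methyl 2,3-anhydro-4,6-O-benzylidene-α-D-allopyranoside | CO[C@H]1O[C@@H]2CO[C@@H](c3ccccc3)O[C@H]2[C@H]4O[C@@H]14 | intermediate
5 | methyl 4,6-O-benzylidene-2-O-(4-methoxybenzyl)-α-D-altropyranoside | CO[C@H]1O[C@@H]2CO[C@@H](c3ccccc3)O[C@H]2[C@@H](O)[C@@H]1OCc4ccc(OC)cc4 | intermediate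
6 | benzoyl chloride | O=C(Cl)c1ccccc1 | starting material
7 | methyl 3-O-benzoyl-4,6-O-benzylidene-2-O-(4-methoxybenzyl)-α-D-altropyranoside | CO[C@H]1O[C@@H]2CO[C@@H](c3ccccc3)O[C@H]2[C@@H](OC(=O)c4ccccc4)[C@@H]1OCc5ccc(OC)cc5 | intermediate
8 | methyl 3-O-benzoyl-2-O-(4-methoxybenzyl)-α-D-altropyranoside | CO[C@H]1O[C@H](CO)[C@@H](O)[C@@H](OC(=O)c2ccccc2)[C@@H]1OCc3ccc(OC)cc3 | intermediate
9 | methyl 3-O-benzoyl-6-O-(tert-butyldimethylsilyl)-2-O-(4-methoxybenzyl)-α-D-altropyranoside | CO[C@H]1O[C@H](CO[Si](C)(C)C(C)(C)C)[C@@H](O)[C@@H](OC(=O)c2ccccc2)[C@@H]1OCc3ccc(OC)cc3 | intermediate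
10 | methyl 3-O-benzoyl-6-O-(tert-butyldimethylsilyl)-2-O-(4-methoxybenzyl)-α-D-arabino-hexopyranosid-4-ulose | CO[C@H]1O[C@H](CO[Si](C)(C)C(C)(C)C)C(=O)[C@@H](OC(=O)c2ccccc2)[C@@H]1OCc3ccc(OC)cc3 | intermediate
11 | trimethylsulfoxonium iodide | C[S+](C)(C)=O.[I-] | starting material
12 | methyl 4,4¹-anhydro-3-O-benzoyl-6-O-(tert-butyldimethylsilyl)-4-C-(hydroxymethyl)-2-O-(4-methoxybenzyl)-α-D-idopyranoside (spiro-oxirane, O β, CH2 α) | CO[C@H]1O[C@H](CO[Si](C)(C)C(C)(C)C)[C@@]4(CO4)[C@@H](OC(=O)c2ccccc2)[C@@H]1OCc3ccc(OC)cc3 | intermediate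
13 | benzoic acid | O=C(O)c1ccccc1 | starting material
14 | methyl 3-O-benzoyl-4-C-(benzoyloxymethyl)-6-O-(tert-butyldimethylsilyl)-2-O-(4-methoxybenzyl)-α-D-idopyranoside | CO[C@H]1O[C@H](CO[Si](C)(C)C(C)(C)C)[C@@](O)(COC(=O)c4ccccc4)[C@@H](OC(=O)c2ccccc2)[C@@H]1OCc3ccc(OC)cc3 | intermediate
15 | methyl 3-O-benzoyl-4-C-(benzoyloxymethyl)-2-O-(4-methoxybenzyl)-α-D-idopyranoside | CO[C@H]1O[C@H](CO)[C@@](O)(COC(=O)c4ccccc4)[C@@H](OC(=O)c2ccccc2)[C@@H]1OCc3ccc(OC)cc3 | intermediate
16 | methyl 3-O-benzoyl-4-C-(benzoyloxymethyl)-6-deoxy-6-iodo-2-O-(4-methoxybenzyl)-α-D-idopyranoside | CO[C@H]1O[C@H](CI)[C@@](O)(COC(=O)c4ccccc4)[C@@H](OC(=O)c2ccccc2)[C@@H]1OCc3ccc(OC)cc3 | intermediate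
17 | methyl 3-O-benzoyl-4-C-(benzoyloxymethyl)-6-deoxy-2-O-(4-methoxybenzyl)-hex-5-enopyranoside (C-1 to C-4 as in 16) | CO[C@H]1OC(=C)[C@@](O)(COC(=O)c4ccccc4)[C@@H](OC(=O)c2ccccc2)[C@@H]1OCc3ccc(OC)cc3 | intermediate
18 | acyclic 5-keto aldehyde from 17 with C-6 bound to Hg(OCOCF3) (not isolated) | O=C[C@@H](OCc1ccc(OC)cc1)[C@H](OC(=O)c2ccccc2)[C@](O)(COC(=O)c3ccccc3)C(=O)C[Hg]OC(=O)C(F)(F)F | intermediate
19 | [(1R,4R,5R,6S)-6-(benzoyloxy)-1,4-dihydroxy-5-[(4-methoxybenzyl)oxy]-2-oxocyclohexyl]methyl benzoate | O=C(OC[C@]1(O)C(=O)C[C@@H](O)[C@@H](OCc2ccc(OC)cc2)[C@@H]1OC(=O)c3ccccc3)c4ccccc4 | intermediate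
20 | 4-O-methanesulfonate of 19 (not isolated) | O=C(OC[C@]1(O)C(=O)C[C@@H](OS(C)(=O)=O)[C@@H](OCc2ccc(OC)cc2)[C@@H]1OC(=O)c3ccccc3)c4ccccc4 | intermediate
21 | [(1R,5R,6S)-6-(benzoyloxy)-1-hydroxy-5-[(4-methoxybenzyl)oxy]-2-oxocyclohex-3-en-1-yl]methyl benzoate | O=C(OC[C@]1(O)C(=O)C=C[C@@H](OCc2ccc(OC)cc2)[C@@H]1OC(=O)c3ccccc3)c4ccccc4 | intermediate
22 | [(1R,5R,6S)-6-(benzoyloxy)-1,5-dihydroxy-2-oxocyclohex-3-en-1-yl]methyl benzoate | O=C(OC[C@]1(O)C(=O)C=C[C@@H](O)[C@@H]1OC(=O)c2ccccc2)c3ccccc3 | target

**Totals and risks**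

Total step count: 15. Longest linear sequence: 15 steps (1 → 22).

The three steps most likely to fail:

Step 8. The risk is poor facial selectivity in the ylide addition: the carbon may enter on the β face if the α-axial benzoate outweighs the syn-axial C-2 ether, and base-induced enolisation of the α-benzoyloxy ketone would aggravate this. The fallback sets out from ketone 10 and reverses the order of bond formation at C-4. Non-basic Takai–Lombardo methylenation (Zn, CH2Br2, TiCl4, THF–CH2Cl2) should give the 4-deoxy-4-C-methylene sugar F1. Epoxidation of this exocyclic alkene (m-CPBA, NaHCO3, CH2Cl2) then delivers oxygen, not carbon, to the ring carbon, so a bias toward the β face now leads to the required β-oxirane. The route is rejoined at 12.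

Step 13. The risk is stalling of the mercury cycle: slow oxymercuration of an enol ether flanked by the tertiary carbinol, protodemercuration of 18 before ring closure, or competing mercuration of the anisyl ring. The fallback sets out from 17 and separates unmasking from ring closure. Mild acid hydrolysis of the enol ether (PPTS, acetone–H2O, 40 °C) should release the metal-free 6-deoxyhexos-5-ulose F2, a keto aldehyde that may exist partly as cyclic hemiacetals. Amine-catalysed intramolecular aldolisation (pyrrolidine–AcOH or L-proline, DMSO, rt) should then close the same C3–C4 bond through the methyl-ketone enamine. The route is rejoined at 19.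

Step 9. The risk is slow SN2 opening at the oxirane CH2 beside the crowded quaternary carbon, with migration of the 3-O-benzoyl group to the tertiary alkoxide as the competing process. The fallback sets out from ketone 10 and brings in C7 as a vinyl group. Organocerium addition (CH2=CHMgBr, CeCl3, THF, −78 °C), with carbon again expected from the α face, should give the tertiary allylic alcohol F3. Ozonolysis with borohydride work-up (O3, CH2Cl2–MeOH, −78 °C; then NaBH4) should give the 4-C-hydroxymethyl diol F4. Selective benzoylation of the primary hydroxyl (BzCl 1.05 equiv, pyridine, CH2Cl2, −20 °C) leads back to 14.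

Further compounds
F1 | step 8 | methyl 3-O-benzoyl-6-O-(tert-butyldimethylsilyl)-4-deoxy-4-C-methylene-2-O-(4-methoxybenzyl)-α-D-arabino-hexopyranoside | CO[C@H]1O[C@H](CO[Si](C)(C)C(C)(C)C)C(=C)[C@@H](OC(=O)c2ccccc2)[C@@H]1OCc3ccc(OC)cc3
F2 | step 13 | 3-O-benzoyl-4-C-(benzoyloxymethyl)-6-deoxy-2-O-(4-methoxybenzyl)-hexos-5-ulose (open-chain keto aldehyde, C-2 to C-4 as in 17) | O=C[C@@H](OCc1ccc(OC)cc1)[C@H](OC(=O)c2ccccc2)[C@](O)(COC(=O)c3ccccc3)C(C)=O
F3 | step 9 | methyl 3-O-benzoyl-6-O-(tert-butyldimethylsilyl)-2-O-(4-methoxybenzyl)-4-C-vinyl-α-D-idopyranoside | CO[C@H]1O[C@H](CO[Si](C)(C)C(C)(C)C)[C@@](O)(C=C)[C@@H](OC(=O)c2ccccc2)[C@@H]1OCc3ccc(OC)cc3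
F4 | step 9 | methyl 3-O-benzoyl-6-O-(tert-butyldimethylsilyl)-4-C-(hydroxymethyl)-2-O-(4-methoxybenzyl)-α-D-idopyranoside | CO[C@H]1O[C@H](CO[Si](C)(C)C(C)(C)C)[C@@](O)(CO)[C@@H](OC(=O)c2ccccc2)[C@@H]1OCc3ccc(OC)cc3
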